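**Retrosynthetic overview**
- The target comes from the macrocyclic 6,9,11-triol by diacetylation; the ten-membered ring is closed last at C6–C7 by an electrochemical, chromium-catalysed ring-closing alkenylation of a seco bromo-aldehyde.
- The seco aldehyde is cut at C3–C4 (B-alkyl Suzuki coupling) and at C2=C3 (Z-selective iodo-olefination of a lactol).
- The lactol is cut at C8–C9: allylation of a bicyclic oxocarbenium ion on its convex face; the mixed acetal precursor comes from photochemical ring expansion of a cyclobutanone.
- The cyclobutanone comes from a [2+2] cycloaddition of acetoxyketene with (R)-α-phellandrene, which carries C14 and relays it to C1, C10, C11 and C9; the C11 alcohol is installed by Mukaiyama hydration.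
- Ring order: six-membered ring bought; four-membered ring (temporary); five-membered cyclic acetal (temporary); ten-membered ring.

Assumption: commercial (R)-(−)-α-phellandrene is used enantiomerically pure (fractionated if needed); atom labels C1–C20 are the eunicellane positions of the target, which is taken as the (1S,2Z,6R,9R,10S,11R,14R) isomer written in the given SMILES.

**Step 1**
Reactants: 1 (R)-(−)-α-phellandrene; 2 acetoxyacetyl chloride
Product: 4 acetoxycyclobutanone (5-isopropyl-2-methyl-7-oxobicyclo[4.2.0]oct-2-en-8-yl acetate; cis ring fusion; four-membered ring anti to isopropyl; carbonyl C2 on C1 and acetoxy carbon C9 on C10), via acetoxyketene 3 (not isolated)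
Conditions: Et3N (1.5 equiv), 1 (3 equiv, excess recovered), toluene, 70 °C, 2 added over 6 h
Reagents that add atoms: none
Why: Ketene–alkene [2+2] cycloaddition at the disubstituted C1=C10 bond of the diene (carbonyl carbon to the diene terminus C1) on the face anti to the C14 isopropyl group, which sets C1 and C10 as a cis pair; the closest precedent is an alkoxyketene adding to this same diene.

**Step 2**
Reactants: 4 acetoxycyclobutanone
Product: 5 hydroxy acetoxycyclobutanone (2-hydroxy-5-isopropyl-2-methyl-7-oxobicyclo[4.2.0]octan-8-yl acetate; C11 hydroxyl cis to H10)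
Conditions: Co(acac)2 (20 mol %), PhSiH3 (2.5 equiv), O2 (1 atm), THF, 23 °C
Reagents that add atoms: dioxygen, O=O
Why: Mukaiyama hydration (hydrogen-atom transfer to C12, then O2 capture of the tertiary C11 radical) is Markovnikov, and the radical is trapped on the convex face anti to the four-membered ring, giving the 11R alcohol (minor epimer removed by chromatography).

**Step 3**
Reactants: 5 hydroxy acetoxycyclobutanone
Product: 7 mixed bis-acetal (7-hydroxy-4-isopropyl-3-methoxy-7-methyloctahydro-2-benzofuran-1-yl acetate; C9 acetoxy acetal and C2 methyl acetal; anomer mixtures), via oxacarbene 6 (not isolated)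
Conditions: hν (medium-pressure Hg lamp, Pyrex), MeOH, NaHCO3 (solid), 10 °C
Reagents that add atoms: methanol, CO
Why: Photochemical ring expansion of a cyclobutanone (Norrish alpha-cleavage on the oxygen-bearing side, reclosure on oxygen to the oxacarbene, O–H insertion of methanol) leaves C1, C10, C11 and C14 untouched and gives a cyclic bis-acetal with two different leaving groups.

**Step 4**
Reactants: 7 mixed bis-acetal; 8 (2-bromoallyl)trimethylsilane
Product: 11 lactol (cis-fused octahydro-2-benzofuran with C2 lactol OH; 9R 2-bromoallyl group cis to H10; C11 tertiary OH), via oxocarbenium ion 9 (not isolated), via methyl acetal 10 (not isolated)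
Conditions: 8 (2 equiv), BF3·OEt2 (30 mol %), CH2Cl2, −78 to −40 °C; then 1 M aq. HCl, THF, 23 °C
Reagents that add atoms: water, O
Why: Hosomi–Sakurai allylation in which the anomeric acetate ionises far faster than the methyl acetal and the silane attacks the cis-fused bicyclic oxocarbenium ion on its convex face (cis to H10), setting C9 as R; the acidic work-up then hydrolyses the remaining methyl acetal to the lactol.

**Step 5**
Reactants: 11 lactol; 12 ethyltriphenylphosphonium iodide
Product: 16 Z-vinyl iodide diol (cyclohexane with C1 (Z)-2-iodoprop-1-enyl; C10 (1R)-3-bromo-1-hydroxybut-3-enyl; C11 OH and methyl; C14 isopropyl), via ethylidene ylide 13 (not isolated), via iodophosphonium salt 14 (not isolated), via iodo ylide 15 (not isolated)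
Conditions: 12 (4 equiv), n-BuLi, THF, 23 °C; I2, −78 °C; NaN(SiMe3)2, −20 °C; then 11, THF/DMPU, −78 to −20 °C
Reagents that add atoms: iodine, II
Why: Wittig olefination with the alpha-iodo ylide (Stork–Zhao type) on the open hydroxy-aldehyde form of the lactol gives the Z-iodoalkene (iodine cis to C1) through the kinetically favoured cis-oxaphosphetane and frees the C9 hydroxyl.

**Step 6**
Reactants: 16 Z-vinyl iodide diol; 17 acrolein diethyl acetal
Product: 20 seco bromo-aldehyde (C1 side chain (1Z)-2-methyl-5-oxopent-1-enyl; C10 side chain (1R)-3-bromo-1-hydroxybut-3-enyl), via alkylborane 18 (not isolated), via diethyl acetal 19 (not isolated)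
Conditions: 17, 9-BBN, THF, 23 °C; then 16, Pd(dppf)Cl2 (5 mol %), AsPh3 (10 mol %), Cs2CO3, DMF/THF/H2O, 23 °C; then 1 M aq. HCl, THF, 23 °C
Reagents that add atoms: water, O
Why: B-alkyl Suzuki–Miyaura coupling proceeds with retention of alkene geometry (C1 and C4 cis) and at room temperature the C–I bond reacts in preference to the alkenyl C–Br bond; the acidic work-up unmasks the C6 aldehyde.

**Step 7**
Reactants: 20 seco bromo-aldehyde
Product: 21 macrocyclic triol ((1S,2Z,6R,9R,10S,11R,14R)-eunicella-2,7(16)-diene-6,9,11-triol)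
Conditions: CrCl2 (20 mol %), NiCl2(dme) (3 mol %), 2,9-dimethyl-1,10-phenanthroline (4 mol %), LiBr (0.1 M), DMF, undivided cell, Al anode, Ni-foam cathode, constant current 2 mA (2.4 F/mol), 20 added by syringe pump over 10 h to 3 mM, 23 °C; aq. NH4Cl
Reagents that add atoms: none
Why: Proposed new method: chromium-electrocatalytic ring-closing Nozaki–Hiyama–Kishi alkenylation to a ten-membered carbocycle; the cathode regenerates divalent chromium from trivalent chromium, zerovalent nickel inserts into the C7–Br bond and passes the alkenyl group to chromium, the alkenylchromium adds to the tethered C6 aldehyde, and aluminium cations from the sacrificial anode take over the alkoxide so that chromium turns over without silyl chloride and the two free hydroxyls are tolerated; feeding 20 at the rate of charge passed keeps the organochromium concentration minute and favours ring closure over dimerisation; C6 is set by the existing centres because the C9 alkoxide and the aldehyde oxygen bind the same chromium (chelate through C7–C8–C9–O), placing both oxygens on one face of the forming ring (6,9-cis, 6R); the closest known reactions are intermolecular chromium-catalytic electrochemical Nozaki–Hiyama–Kishi couplings and stoichiometric CrCl2/NiCl2 closures of medium rings.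

**Step 8**
Reactants: 21 macrocyclic triol
Product: 22 CNP0303839.1 ((1S,2Z,6R,9R,10S,11R,14R)-6,9-diacetoxyeunicella-2,7(16)-dien-11-ol)
Conditions: Ac2O (3 equiv), pyridine, DMAP (5 mol %), CH2Cl2, 0 to 23 °C
Reagents that add atoms: acetic anhydride, CC(=O)OC(C)=O
Why: Acylation of the two secondary alcohols with retention at C6 and C9; the hindered tertiary C11 alcohol is not acetylated under these mild conditions.

**Compound list**
1 | (R)-(−)-α-phellandrene, (5R)-2-methyl-5-(propan-2-yl)cyclohexa-1,3-diene | CC1=CC[C@H](C(C)C)C=C1 | starting material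
2 | acetoxyacetyl chloride | CC(=O)OCC(Cl)=O | starting material
3 | acetoxyketene | CC(=O)OC=C=O | intermediate
4 | acetoxycyclobutanone, 5-isopropyl-2-methyl-7-oxobicyclo[4.2.0]oct-2-en-8-yl acetate (cis-fused, anti to isopropyl; C9 epimers, endo major) | O=C1C(OC(C)=O)[C@@H]2[C@H]1[C@@H](C(C)C)CC=C2C | intermediate
5 | hydroxy acetoxycyclobutanone (C11 OH cis to H10; C9 epimers) | O=C1C(OC(C)=O)[C@@H]2[C@H]1[C@@H](C(C)C)CC[C@@]2(C)O | intermediate
6 | oxacarbene (carbene at C2, ring oxygen between C2 and C9) | [C]1OC(OC(C)=O)[C@@H]2[C@H]1[C@@H](C(C)C)CC[C@@]2(C)O | intermediate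
7 | mixed bis-acetal (C9 acetoxy, C2 methoxy; anomer mixtures) | COC1OC(OC(C)=O)[C@@H]2[C@H]1[C@@H](C(C)C)CC[C@@]2(C)O | intermediate
8 | (2-bromoallyl)trimethylsilane | C=C(Br)C[Si](C)(C)C | starting material
9 | oxocarbenium ion at C9 | COC1[O+]=C[C@@H]2[C@H]1[C@@H](C(C)C)CC[C@@]2(C)O | intermediate
10 | methyl acetal (9R 2-bromoallyl cis to H10; C2 anomers) | COC1O[C@H](CC(Br)=C)[C@@H]2[C@H]1[C@@H](C(C)C)CC[C@@]2(C)O | intermediate
11 | lactol (C2 anomers) | OC1O[C@H](CC(Br)=C)[C@@H]2[C@H]1[C@@H](C(C)C)CC[C@@]2(C)O | intermediate
12 | ethyltriphenylphosphonium iodide | CC[P+](c1ccccc1)(c1ccccc1)c1ccccc1.[I-] | starting material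
13 | ethylidenetriphenylphosphorane | CC=P(c1ccccc1)(c1ccccc1)c1ccccc1 | intermediate
14 | (1-iodoethyl)triphenylphosphonium iodide | CC(I)[P+](c1ccccc1)(c1ccccc1)c1ccccc1.[I-] | intermediate
15 | (1-iodoethylidene)triphenylphosphorane | CC(I)=P(c1ccccc1)(c1ccccc1)c1ccccc1 | intermediate
16 | Z-vinyl iodide diol | C=C(Br)C[C@@H](O)[C@@H]1[C@H](/C=C(/C)I)[C@@H](C(C)C)CC[C@@]1(C)O | intermediate
17 | acrolein diethyl acetal (3,3-diethoxyprop-1-ene) | C=CC(OCC)OCC | starting material
18 | B-(3,3-diethoxypropyl)-9-borabicyclo[3.3.1]nonane | CCOC(CCB1C2CCCC1CCC2)OCC | intermediate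
19 | diethyl acetal of the seco aldehyde | C=C(Br)C[C@@H](O)[C@@H]1[C@H](/C=C(/C)CCC(OCC)OCC)[C@@H](C(C)C)CC[C@@]1(C)O | intermediate
20 | seco bromo-aldehyde | C=C(Br)C[C@@H](O)[C@@H]1[C@H](/C=C(/C)CCC=O)[C@@H](C(C)C)CC[C@@]1(C)O | intermediate
21 | (1S,2Z,6R,9R,10S,11R,14R)-eunicella-2,7(16)-diene-6,9,11-triol | C=C1C[C@@H](O)[C@@H]2[C@H](/C=C(/C)CC[C@H]1O)[C@@H](C(C)C)CC[C@@]2(C)O | intermediate
22 | CNP0303839.1, the 6,9-diacetate of 21 | C=C1C[C@@H](OC(C)=O)[C@@H]2[C@H](/C=C(/C)CC[C@H]1OC(C)=O)[C@@H](C(C)C)CC[C@@]2(C)O | target

**Totals**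
Total step count: 8. Longest linear sequence: 8 steps (1 to 22).

**Steps most likely to fail, with fallbacks**

Step 7 (the proposed new ring closure; risks are oligomerisation, loss of bromine by protonation, and the wrong C6 epimer, since the chelate model is untested on this ring). Fallback with known chemistry and a different ring-closing bond (C3–C4): set out from methyl acetal 10, isolated by leaving out the acid treatment of step 4. A stoichiometric Nozaki–Hiyama–Kishi coupling (CrCl2 4 equiv, NiCl2 1 mol %, DMSO) with acrolein gives the divinyl carbinol F1 as C6 epimers that are separated, the 6R isomer being carried on. Aqueous HCl in THF gives the lactol F2, and iodo-olefination as in step 5 gives the vinyl iodide F3. 9-BBN then hydroborates only the monosubstituted C4=C5 vinyl group, and Pd(dppf)Cl2/AsPh3/Cs2CO3 at 2 mM closes the ring by intramolecular B-alkyl Suzuki–Miyaura coupling, coming back to the route at triol 21.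

Step 5 (the iodo ylide is unstable and the lactol opens slowly; C1 could epimerise through the open aldehyde). Fallback: set out from lactol 11. Still–Gennari olefination with methyl 2-[bis(2,2,2-trifluoroethoxy)phosphoryl]propanoate (KN(SiMe3)2, 18-crown-6) gives the Z-enoate F4. DIBAL-H gives the Z-allylic alcohol F5, and CBr4/PPh3 at −20 °C converts only the primary allylic hydroxyl into the allylic bromide F6. Alkylation with the lithium aza-enolate of acetaldehyde N-tert-butylimine (from LiN(i-Pr)2, excess) gives the imine F7, which aqueous oxalic acid hydrolyses, coming back to the route at aldehyde 20.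

Step 4 (the methyl acetal may ionise too, and the bromo-substituted allylsilane is a weak nucleophile). Fallback that does not rely on selective ionisation: set out from 5. Acid-catalysed methanolysis of the acetate (HCl in MeOH, 0 °C) gives the alpha-hydroxycyclobutanone F8. Pb(OAc)4 in MeOH/benzene cleaves the C2–C9 bond to the cis aldehyde ester F9 (C2 methyl ester, C9 aldehyde). Barbier allylation with 2,3-dibromopropene and indium powder in THF/H2O, which by the Felkin–Anh model (C11 anti to the nucleophile) should give the same 9R centre, is followed by spontaneous lactonisation to the lactone F10. DIBAL-H at −78 °C reduces it, coming back to the route at lactol 11.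

**Further compounds**
F1 | step 7 | divinyl carbinol methyl acetal (6R) | COC1O[C@H](CC(=C)[C@H](O)C=C)[C@@H]2[C@H]1[C@@H](C(C)C)CC[C@@]2(C)O
F2 | step 7 | divinyl carbinol lactol | OC1O[C@H](CC(=C)[C@H](O)C=C)[C@@H]2[C@H]1[C@@H](C(C)C)CC[C@@]2(C)O
F3 | step 7 | Z-vinyl iodide triene triol | C=C[C@@H](O)C(=C)C[C@@H](O)[C@@H]1[C@H](/C=C(/C)I)[C@@H](C(C)C)CC[C@@]1(C)O
F4 | step 5 | Z-enoate | C=C(Br)C[C@@H](O)[C@@H]1[C@H](/C=C(/C)C(=O)OC)[C@@H](C(C)C)CC[C@@]1(C)O
F5 | step 5 | Z-allylic alcohol | C=C(Br)C[C@@H](O)[C@@H]1[C@H](/C=C(/C)CO)[C@@H](C(C)C)CC[C@@]1(C)O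
F6 | step 5 | Z-allylic bromide | C=C(Br)C[C@@H](O)[C@@H]1[C@H](/C=C(/C)CBr)[C@@H](C(C)C)CC[C@@]1(C)O
F7 | step 5 | N-tert-butyl imine of 20 | C=C(Br)C[C@@H](O)[C@@H]1[C@H](/C=C(/C)CCC=NC(C)(C)C)[C@@H](C(C)C)CC[C@@]1(C)O
F8 | step 4 | alpha-hydroxycyclobutanone | O=C1C(O)[C@@H]2[C@H]1[C@@H](C(C)C)CC[C@@]2(C)O
F9 | step 4 | cis aldehyde ester | O=C[C@@H]1[C@H](C(=O)OC)[C@@H](C(C)C)CC[C@@]1(C)O
F10 | step 4 | allylated lactone | O=C1O[C@H](CC(Br)=C)[C@@H]2[C@H]1[C@@H](C(C)C)CC[C@@]2(C)O
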